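The zeta run is our one earlier flask. It ran at 110 °C with 0.29 mol% of free catalyst, more than the 0.19 mol% of the new flasks.

| flask | starting material | free catalyst | temperature | remark | time |
|---|---|---|---|---|---|
| zeta | 0.027 M | 0.29 mol% | 110 °C | run made earlier |  |
| Thursday's | 0.027 M | 0.19 mol% | 110 °C |  | 15 min |
| Saturday's | 0.027 M | 0.19 mol% | 50 °C |  | 15 min |
| Friday's | 0.027 M | 0.19 mol% | 70 °C |  | 15 min |
| Wednesday's | 0.027 M | 0.19 mol% | 90 °C |  | 15 min |

zeta run (percent of the starting material charged): time / min: product / % = 0.250: 7.8; 0.833: 26.7; 1.33: 41.2; 2.00: 59.2; 3.00: 83.0

(standard deviation of a reading: 0.3 percentage points)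

- the earlier runs do not show what temperature does; that part of a forecast is a guess
- no earlier run changes the charge of free catalyst; that part of a forecast is a guess

- the flask with the highest amount of product, in percent of the starting material charged ("all alike" if they lie within 1.5 percentage points) (Thursday's / Saturday's / Friday's / Wednesday's / all alike)
- final product, as a percentage of the starting material charged, in Thursday's
- final product, as a percentage of the starting material charged, in Saturday's
- final product, as a percentage of the starting material charged, in Friday's
- final product, as a percentage of the starting material charged, in Wednesday's

We ask first what the end state must be. In the zeta run, product is still rising when it reads 83.0% at 3.00 min, so we take full conversion as the end and ask how fast it is approached. Between the first and last readings of the zeta run, the fraction of the charge turned per minute, divided by the catalyst charged as a fraction of the same charge, is 94.3 min⁻¹: the turnover frequency. To reach full conversion in 15 min with 0.19 mol%, a flask needs 35.1 min⁻¹. The zeta figure is larger, so Thursday's, at the same 110 °C, should end near full conversion.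

But the slope of the zeta run eases. Its last interval gives 82.1 min⁻¹, less than the average. That still clears the need. A second objection is harder: we assume that rate follows the catalyst charged, and no earlier run tests this. Still, by this reckoning Thursday's needs an average of just 42.8% of that late figure to reach the end in time. Temperature is a guess as well. For a flask short of the need, we read the same quantity the other way: the fraction of the charge turned is the average turnover frequency times the loading times the time. We commit to Thursday's on top and to less product in colder flasks, without figures of our own for those.

The forecast names Thursday's, with 98% in Thursday's, 72% in Wednesday's, 22% in Friday's and 5% in Saturday's. Its ground for the cold side is “I guess Ea ≈ 70 kJ/mol, which is uncertain”. By our measure, its Wednesday's figure is an average of 25.3 min⁻¹, under the need.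

The flasks give 99.9% in Thursday's, 49.8% in Wednesday's, 9.45% in Friday's and 1.31% in Saturday's, so Thursday's holds the most product. This is what ran:

    2 catalyst intermediate A → spent catalyst (k = 719 M⁻¹ min⁻¹, Ea = 48.0 kJ mol⁻¹)
    starting material + free catalyst → catalyst intermediate A (k = 2.58 × 10⁵ M⁻¹ min⁻¹, Ea = 50.0 kJ mol⁻¹)
    catalyst intermediate B → free catalyst + product (k = 149 min⁻¹, Ea = 83.0 kJ mol⁻¹)
    catalyst intermediate A → catalyst intermediate B (k = 28.2 min⁻¹, Ea = 96.0 kJ mol⁻¹)
    (constants at 90 °C)

At 15.0 min, Wednesday's holds 47.1% of its catalyst as catalyst intermediate A, 8.91% as catalyst intermediate B, 43.7% as spent catalyst and 0.381% as free catalyst. Its average turnover frequency is 17.5 min⁻¹, half of the need and less than the forecast's figure. The neighbour, a repeat of Saturday's at 65 °C, gives 5.95%, an average turnover frequency of 2.09 min⁻¹.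

The runs come from a simulation from invented constants, and the scatter is random.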